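## Retrosynthetic overview

1. Target ⇒ desilylation and Claisen closure of ring B (C3–C2) from an aryl β-diketone. Its ArCO–C3 bond is the key disconnection: the acyl anion (carbene/Breslow form) of a protected protocatechualdehyde is alkylated by an α-chloroketone, so two electrophilic carbons are joined.
2. α-Chloroketone ⇒ ClCH2Li plus the C5 ester of a fully substituted cyclohexanone diester (ring A).
3. Ring A quaternary centres ⇒ C5 geranylation and tandem C8 methylation/C1 prenylation, both anti to the C7 geranyl group.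
4. Ring A ⇒ amine-catalysed asymmetric Michael/protonation/Knoevenagel annulation of an α-methylene ketone with dimethyl 3-oxopentanedioate (sets C7).
5. α-Methylene ketone ⇒ acetylacetone, geranyl bromide and formaldehyde. Ring order: ring A first, ring B last.

Abbreviations: geranyl = (2E)-3,7-dimethylocta-2,6-dien-1-yl; prenyl = 3-methylbut-2-en-1-yl; TBS = tert-butyldimethylsilyl; C1–C9 in the text are the bicyclo[3.3.1]nonane positions of the target.

Assumption: in step 3 whichever pseudoenantiomer of the amine delivers the (S) centre is used, and ClCH2Li in step 6 is drawn on the less hindered C5 ester (attack on the C1 ester converges on the same final product).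

## Route

**Step 1**
Reactants: 1 pentane-2,4-dione; 2 geranyl bromide [(2E)-1-bromo-3,7-dimethylocta-2,6-diene]
Product: 3 3-[(2E)-3,7-dimethylocta-2,6-dien-1-yl]pentane-2,4-dione
Conditions: K2CO3, acetone, 56 °C (2 equiv of 1)
Reagents that add atoms: none
Why: SN2 C-alkylation of the acetylacetone enolate by the primary allylic bromide (β-diketone alkylation), with excess 1 suppressing dialkylation and the E olefin untouched.

**Step 2**
Reactants: 3 3-geranylpentane-2,4-dione
Product: 4 (5E)-6,10-dimethyl-3-methylideneundeca-5,9-dien-2-one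
Conditions: 37% aq. CH2O, K2CO3, H2O/THF, rt
Reagents that add atoms: formaldehyde, C=O
Why: Deacetylative α-methylenation: aldol addition to formaldehyde, retro-Claisen loss of acetate and E1cB elimination give the α-methylene ketone.

**Step 3**
Reactants: 4 (5E)-6,10-dimethyl-3-methylideneundeca-5,9-dien-2-one; 5 dimethyl 3-oxopentanedioate (1.5 equiv)
Product: 6 dimethyl (5S)-5-geranyl-4-methyl-2-oxocyclohex-3-ene-1,3-dicarboxylate (C1 epimers/enol)
Conditions: 9-amino-9-deoxy-epi-quinine or 9-amino-9-deoxy-epi-quinidine (C20H25N3O, 20 mol%, the pseudoenantiomer that gives the (5S)-diester), CF3CO2H (40 mol%), toluene, 0 → 40 °C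
Reagents that add atoms: none
Why: Proposed new method: the primary amine forms an iminium ion with the α-substituted vinyl ketone, the enol of 5 adds (Michael), the resulting enamine is protonated on one face by the catalyst's quinuclidinium to set the C7 centre (S), and the iminium is then trapped by the second active methylene in an intramolecular Knoevenagel condensation that closes ring A; the closest known reaction types are amine-catalysed conjugate addition–enantioselective protonation of α-substituted vinyl ketones and amine-catalysed asymmetric Robinson annulations of β-ketoesters.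

**Step 4**
Reactants: 6 dimethyl (5S)-5-geranyl-4-methyl-2-oxocyclohex-3-ene-1,3-dicarboxylate; 7 prenyl bromide (1-bromo-3-methylbut-2-ene)
Product: 9 dimethyl (3S,5S)-5-geranyl-4,4-dimethyl-2-oxo-3-prenylcyclohexane-1,3-dicarboxylate (C1 epimers/enol), via magnesium bis-enolate 8 (not isolated)
Conditions: MeMgBr (3 equiv), CuBr·SMe2 (0.3 equiv), THF, −40 → 0 °C; then 7 (1.1 equiv), DMPU, 0 °C → rt; aq. NH4Cl
Reagents that add atoms: methylmagnesium bromide, C[Mg]Br
Why: Copper-catalysed 1,4-addition of the methyl Grignard reagent to the alkylidene β-ketoester (after deprotonation of C5–H) builds the C8 gem-dimethyl group, and the ester enolate in 8 is C-alkylated by prenyl bromide on the face opposite the C7 geranyl group (tandem conjugate addition–enolate alkylation), setting the C1 quaternary centre trans to C7.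

**Step 5**
Reactants: 9 dimethyl (3S,5S)-5-geranyl-4,4-dimethyl-2-oxo-3-prenylcyclohexane-1,3-dicarboxylate; 2 geranyl bromide
Product: 10 dimethyl (1R,3S,5S)-1,5-digeranyl-4,4-dimethyl-2-oxo-3-prenylcyclohexane-1,3-dicarboxylate (the two esters cis to each other and to the C5 geranyl group)
Conditions: K2CO3, acetone, 56 °C
Reagents that add atoms: none
Why: β-Ketoester C-alkylation (SN2) in which geranyl bromide enters axially on the face opposite the C7 geranyl group, setting the C5 quaternary centre with both esters cis; the minor epimer and any O-alkyl product are removed by chromatography.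

**Step 6**
Reactants: 10 dimethyl (1R,3S,5S)-1,5-digeranyl-4,4-dimethyl-2-oxo-3-prenylcyclohexane-1,3-dicarboxylate
Product: 11 methyl (1S,3S,5R)-5-(chloroacetyl)-3,5-digeranyl-2,2-dimethyl-6-oxo-1-prenylcyclohexane-1-carboxylate
Conditions: ICH2Cl (1.5 equiv), MeLi·LiBr (1.4 equiv), THF/Et2O, −78 °C; aq. NH4Cl at −78 °C
Reagents that add atoms: chloroiodomethane, ClCI
Why: Carbenoid homologation of an ester: chloromethyllithium made in situ by iodine–lithium exchange adds once to the less hindered C5 ester of the non-enolisable diester, and the tetrahedral lithium hemiketal survives at −78 °C until quench, so the α-chloroketone forms without attack on the doubly neopentyl C9 ketone.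

**Step 7**
Reactants: 12 3,4-dihydroxybenzaldehyde
Product: 13 3,4-bis(tert-butyldimethylsilyloxy)benzaldehyde
Conditions: TBSCl (2.4 equiv), imidazole (5 equiv), DMF, rt
Reagents that add atoms: tert-butyldimethylsilyl chloride, CC(C)(C)[Si](C)(C)Cl
Why: Imidazole-promoted silyl ether formation masks both catechol hydroxyls for the carbene step.

**Step 8**
Reactants: 11 methyl (1S,3S,5R)-5-(chloroacetyl)-3,5-digeranyl-2,2-dimethyl-6-oxo-1-prenylcyclohexane-1-carboxylate; 13 3,4-bis(tert-butyldimethylsilyloxy)benzaldehyde (1.5 equiv)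
Product: 16 oblongifolin D (1S,5S,7S in the drawn enol form), via β-diketone 14 (not isolated), via bis-silyl ether 15 (not isolated)
Conditions: 3-benzyl-5-(2-hydroxyethyl)-4-methylthiazol-3-ium chloride (C13H16ClNOS, 20 mol%), iPr2NEt (1.5 equiv), Bu4NI (20 mol%), THF, 40 °C; then KOtBu (3.5 equiv), THF, 0 → 40 °C; then HF·pyridine (excess), 0 °C → rt
Reagents that add atoms: none
Why: Proposed new method: the thiazolylidene carbene turns aldehyde 13 into its Breslow intermediate (an acyl anion equivalent), which is C-alkylated at the SN2-active CH2X of 11 (X = Cl or I, by direct displacement or electron transfer–radical recombination) and collapses to β-diketone 14 with release of the carbene; KOtBu then drives the Dieckmann (intramolecular Claisen) attack of the diketonate C3 on the cis C1 ester to close ring B without touching the three stereocentres, and HF·pyridine cleaves the aryl silyl ethers; the closest known reaction types are carbene-catalysed alkylation of aldehydes with alkyl halides and sulfonates (polar and radical variants) and Claisen cyclisations of polyketo esters to 2-acylcyclohexane-1,3-diones.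

## Compound list

1 | pentane-2,4-dione | CC(=O)CC(C)=O | starting material
2 | geranyl bromide, (2E)-1-bromo-3,7-dimethylocta-2,6-diene | CC(C)=CCC/C(C)=C/CBr | starting material
3 | 3-[(2E)-3,7-dimethylocta-2,6-dien-1-yl]pentane-2,4-dione | CC(C)=CCC/C(C)=C/CC(C(C)=O)C(C)=O | intermediate
4 | (5E)-6,10-dimethyl-3-methylideneundeca-5,9-dien-2-one | CC(C)=CCC/C(C)=C/CC(=C)C(C)=O | intermediate
5 | dimethyl 3-oxopentanedioate | COC(=O)CC(=O)CC(=O)OC | starting material
6 | dimethyl (5S)-5-geranyl-4-methyl-2-oxocyclohex-3-ene-1,3-dicarboxylate | CC(C)=CCC/C(C)=C/C[C@H]1CC(C(=O)OC)C(=O)C(C(=O)OC)=C1C | intermediate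
7 | prenyl bromide, 1-bromo-3-methylbut-2-ene | CC(C)=CCBr | starting material
8 | bis(bromomagnesium) dienolate of dimethyl (5S)-5-geranyl-4,4-dimethyl-2-oxocyclohexane-1,3-dicarboxylate | CC(C)=CCC/C(C)=C/C[C@H]1CC(C(=O)OC)=C(O[Mg]Br)C(=C(OC)O[Mg]Br)C1(C)C | intermediate
9 | dimethyl (3S,5S)-5-geranyl-4,4-dimethyl-2-oxo-3-prenylcyclohexane-1,3-dicarboxylate | CC(C)=CCC/C(C)=C/C[C@H]1CC(C(=O)OC)C(=O)[C@@](CC=C(C)C)(C(=O)OC)C1(C)C | intermediate
10 | dimethyl (1R,3S,5S)-1,5-digeranyl-4,4-dimethyl-2-oxo-3-prenylcyclohexane-1,3-dicarboxylate | CC(C)=CCC/C(C)=C/C[C@H]1C[C@@](C/C=C(\C)CCC=C(C)C)(C(=O)OC)C(=O)[C@@](CC=C(C)C)(C(=O)OC)C1(C)C | intermediate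
11 | methyl (1S,3S,5R)-5-(chloroacetyl)-3,5-digeranyl-2,2-dimethyl-6-oxo-1-prenylcyclohexane-1-carboxylate | CC(C)=CCC/C(C)=C/C[C@H]1C[C@@](C/C=C(\C)CCC=C(C)C)(C(=O)CCl)C(=O)[C@@](CC=C(C)C)(C(=O)OC)C1(C)C | intermediate
12 | 3,4-dihydroxybenzaldehyde | O=Cc1ccc(O)c(O)c1 | starting material
13 | 3,4-bis(tert-butyldimethylsilyloxy)benzaldehyde | O=Cc1ccc(O[Si](C)(C)C(C)(C)C)c(O[Si](C)(C)C(C)(C)C)c1 | intermediate
14 | methyl (1S,3S,5S)-5-{3-[3,4-bis(tert-butyldimethylsilyloxy)phenyl]-3-oxopropanoyl}-3,5-digeranyl-2,2-dimethyl-6-oxo-1-prenylcyclohexane-1-carboxylate | CC(C)=CCC/C(C)=C/C[C@H]1C[C@@](C/C=C(\C)CCC=C(C)C)(C(=O)CC(=O)c2ccc(O[Si](C)(C)C(C)(C)C)c(O[Si](C)(C)C(C)(C)C)c2)C(=O)[C@@](CC=C(C)C)(C(=O)OC)C1(C)C | intermediate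
15 | 3',4'-bis-O-(tert-butyldimethylsilyl)oblongifolin D | CC(C)=CCC/C(C)=C/C[C@H]1C[C@]2(C/C=C(\C)CCC=C(C)C)C(=O)[C@@](CC=C(C)C)(C(=O)C(C(=O)c3ccc(O[Si](C)(C)C(C)(C)C)c(O[Si](C)(C)C(C)(C)C)c3)=C2O)C1(C)C | intermediate
16 | oblongifolin D | CC(C)=CCC/C(C)=C/C[C@H]1C[C@]2(C/C=C(\C)CCC=C(C)C)C(=O)[C@@](CC=C(C)C)(C(=O)C(C(=O)c3ccc(O)c(O)c3)=C2O)C1(C)C | target

## Step count and risks

Total steps: 8. Longest linear sequence: 7 (steps 1–6 and 8).

**Step 3 (asymmetric annulation).** The enantioselectivity of the protonation is unproven for this substrate, and C7 can epimerise before ring closure. Fallback by resolution: setting out from 4 (with 5), NaOMe in MeOH gives the racemic cyclohexenone diester F1. Condensation with (1R)-1-phenylethan-1-amine (cat. AcOH, toluene, reflux with water removal) gives diastereomeric vinylogous carbamates. The (5S) vinylogous carbamate F2 is separated by crystallisation or chromatography and hydrolysed with aqueous oxalic acid in THF. The route is rejoined at 6.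

**Step 6 (chloromethyllithium homologation).** Double addition, attack at the C9 ketone or poor conversion of the hindered ester are possible. Fallback by a stabilised ylide instead of a carbenoid: setting out from 10, dimethylsulfoxonium methylide (Me3S(O)I, KOtBu, THF, reflux) is acylated by the C5 ester to give the β-keto sulfoxonium ylide F3. Anhydrous HCl (1.1 equiv, THF, 50 °C) then displaces dimethyl sulfoxide. The route is rejoined at 11.

**Step 8 (carbene acyl-anion alkylation/Dieckmann cascade).** The carbene may be alkylated by 11, Darzens or Knoevenagel side reactions may compete, and the diketonate ring closure may be slow. Fallback with normal polarity: setting out from 10, the sodium enolate of 1-[3,4-bis(tert-butyldimethylsilyloxy)phenyl]ethan-1-one F4 (made with TBSCl/imidazole from commercial 3',4'-dihydroxyacetophenone) undergoes a crossed Claisen condensation with the C5 ester (NaH, THF, 60 °C). This gives the β-diketone directly, and the route is rejoined at 14, followed by the KOtBu and HF·pyridine stages of step 8.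

## Further compounds

F1 | step 3 | racemic dimethyl 5-geranyl-4-methyl-2-oxocyclohex-3-ene-1,3-dicarboxylate | CC(C)=CCC/C(C)=C/CC1CC(C(=O)OC)C(=O)C(C(=O)OC)=C1C
F2 | step 3 | dimethyl (5S)-5-geranyl-4-methyl-2-{[(1R)-1-phenylethyl]amino}cyclohexa-1,3-diene-1,3-dicarboxylate | CC(C)=CCC/C(C)=C/C[C@H]1CC(C(=O)OC)=C(N[C@H](C)c2ccccc2)C(C(=O)OC)=C1C
F3 | step 6 | methyl (1S,3S,5R)-5-[2-(dimethyl-oxo-λ6-sulfanylidene)acetyl]-3,5-digeranyl-2,2-dimethyl-6-oxo-1-prenylcyclohexane-1-carboxylate | CC(C)=CCC/C(C)=C/C[C@H]1C[C@@](C/C=C(\C)CCC=C(C)C)(C(=O)C=S(C)(C)=O)C(=O)[C@@](CC=C(C)C)(C(=O)OC)C1(C)C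
F4 | step 8 | 1-[3,4-bis(tert-butyldimethylsilyloxy)phenyl]ethan-1-one | CC(=O)c1ccc(O[Si](C)(C)C(C)(C)C)c(O[Si](C)(C)C(C)(C)C)c1
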